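**Retrosynthetic overview**
1. Last operations: the lactol is released from its methyl acetal, the tertiary acetate comes from the alcohol, and ring A is joined by adding a primary organocerium (the CH2 on the cyclopentane) to (4S)-4-bromo-3,3-dimethylcyclohexanone, which is made apart by a bromonium cyclisation and resolved.
2. The strategy rests on one feature: the cyclopentane shares the bond between the quaternary bridgehead carbon and the one-carbon bridge of the 6-oxabicyclo[3.2.1]octane. With that ring opened the bridge carbon is a plain CH2 lying 1,5 to the diazo carbon of a β-keto ester chain on the bridgehead, so the ring is closed by rhodium carbenoid C–H insertion.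
3. A ring ketone next to the bridgehead would capture the carbenoid as a six-membered carbonyl ylide, so it is converted into the equatorial bromide of the target before the diazo ester is built (two steps the route needs in any case).
4. The bicyclic lactone comes from acid lactonisation of an allylated cyclohexenone β-keto ester, its quaternary carbon from palladium-catalysed asymmetric allylation, and the carbocycle from Birch reduction of methyl 2-methoxy-5-methylbenzoate.
5. Ring order: six-membered carbocycle (from the arene), lactone bridge, cyclopentane (key step), ring A (attached last).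

Key step: step 9

Remark: the lactol hydroxyl of the target (on the face away from the cyclopentane, close to the bromine) is taken to be the thermodynamic anomer and is set by equilibration in the last step; lactol and acetal intermediates are drawn with the same configuration, which is of no consequence.
Remark: the sense of induction of the (R,R)-ligand in step 2 is assumed; the (S,S)-ligand is used if it proves opposite.

**Route**

Step 1
Reactants: 1 methyl 2-methoxy-5-methylbenzoate
Product: 3 methyl 3-methyl-6-oxocyclohex-2-ene-1-carboxylate (racemic β-keto ester), via methyl 2-methoxy-5-methylcyclohexa-2,5-diene-1-carboxylate 2 (not isolated)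
Conditions: Li, NH3(l), THF, t-BuOH (1.5 equiv), −78 °C; NH4Cl; then 1 M HCl, THF, rt
Reagents that add atoms: water, O
Why: Birch reduction of a benzoate puts the two new hydrogens on the ester-bearing carbon and the carbon para to it, leaving methoxy and methyl on the two isolated double bonds, and mild acid hydrolysis of the enol ether then unveils the β-keto ester without touching the trisubstituted alkene; no stereocentre is kept because C-1 is enolisable.

Step 2
Reactants: 3 methyl 3-methyl-6-oxocyclohex-2-ene-1-carboxylate; 4 allyl acetate
Product: 5 methyl (1R)-3-methyl-6-oxo-1-(prop-2-en-1-yl)cyclohex-2-ene-1-carboxylate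
Conditions: [Pd(η3-C3H5)Cl]2 (1 mol%), (R,R)-N,N′-bis(2-diphenylphosphinobenzoyl)-1,2-diaminocyclohexane (2.5 mol%), tetramethylguanidine, toluene, 0 °C
Reagents that add atoms: none
Why: Tsuji–Trost asymmetric allylic alkylation of a cyclic β-keto ester enolate, a soft prochiral nucleophile that is allylated at the doubly activated carbon, the chiral pocket of the diphosphine-bound π-allylpalladium choosing one enolate face and so setting the quaternary centre.

Step 3
Reactants: 5 methyl (1R)-3-methyl-6-oxo-1-(prop-2-en-1-yl)cyclohex-2-ene-1-carboxylate
Product: 6 (1R,5R)-5-methyl-1-(prop-2-en-1-yl)-6-oxabicyclo[3.2.1]octane-2,7-dione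
Conditions: TfOH (1.1 equiv), CH2Cl2, 0 °C → rt; then aq. NaHCO3
Reagents that add atoms: none
Why: acid-mediated demethylative lactonisation of a β,γ-unsaturated ester, in which Markovnikov protonation of the trisubstituted ring alkene gives a tertiary cation that the ester carbonyl on the neighbouring quaternary carbon traps in the only geometry open to a bridge, so the new C–O stereocentre follows from the quaternary one while the monosubstituted allyl alkene is too slow to protonate.

Step 4
Reactants: 6 (1R,5R)-5-methyl-1-(prop-2-en-1-yl)-6-oxabicyclo[3.2.1]octane-2,7-dione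
Product: 7 (1R,2R,5R)-2-hydroxy-5-methyl-1-(prop-2-en-1-yl)-6-oxabicyclo[3.2.1]octan-7-one (axial alcohol; hydroxyl anti to the lactone bridge)
Conditions: LiBH(s-Bu)3 (L-Selectride), THF, −78 °C; AcOH quench
Reagents that add atoms: none
Why: chemoselective ketone reduction by a bulky trialkylborohydride, which avoids the axial path past the two syn-axial hydrogens and attacks equatorially as it does with 2,2-disubstituted cyclohexanones, giving the axial alcohol and leaving the lactone and the alkene untouched.

Step 5
Reactants: 7 (1R,2R,5R)-2-hydroxy-5-methyl-1-(prop-2-en-1-yl)-6-oxabicyclo[3.2.1]octan-7-one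
Product: 8 (1S,2S,5R)-2-bromo-5-methyl-1-(prop-2-en-1-yl)-6-oxabicyclo[3.2.1]octan-7-one (bromine equatorial; cis to the lactone bridge)
Conditions: PPh3, CBr4, toluene, 0 → 70 °C
Reagents that add atoms: carbon tetrabromide, BrC(Br)(Br)Br
Why: Appel bromination with inversion, bromide displacing the axial alkoxyphosphonium group from the equatorial side as is known for axial neopentylic cyclohexanols, while the lactone carbonyl on the adjacent quaternary carbon disfavours ionisation and skeletal shift.

Step 6
Reactants: 8 (1S,2S,5R)-2-bromo-5-methyl-1-(prop-2-en-1-yl)-6-oxabicyclo[3.2.1]octan-7-one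
Product: 9 2-(2-bromo-5-methyl-7-oxo-6-oxabicyclo[3.2.1]octan-1-yl)acetic acid (ring configuration as in 8)
Conditions: RuCl3·xH2O (3 mol%), NaIO4 (5 equiv), MeCN/EtOAc/H2O, rt
Reagents that add atoms: sodium periodate, [Na+].[O-]I(=O)(=O)=O; water, O
Why: ruthenium tetroxide-catalysed oxidative cleavage of the terminal alkene with periodate as the stoichiometric oxidant shortens the allyl group to the acetic acid chain, and the secondary bromide and the lactone are inert under these biphasic conditions.

Step 7
Reactants: 9 2-(2-bromo-5-methyl-7-oxo-6-oxabicyclo[3.2.1]octan-1-yl)acetic acid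
Product: 11 methyl 4-(2-bromo-5-methyl-7-oxo-6-oxabicyclo[3.2.1]octan-1-yl)-3-oxobutanoate (ring configuration as in 8), via acyl imidazole 10 (not isolated)
Conditions: CDI, THF, rt; then Mg(O2CCH2CO2Me)2, THF, rt → 40 °C; 1 M HCl
Reagents that add atoms: magnesium bis(methyl malonate), COC(=O)CC(=O)[O-].COC(=O)CC(=O)[O-].[Mg+2]
Why: Masamune–Brooks homologation, in which the acyl imidazole C-acylates the chelated magnesium malonate half-ester and loss of CO2 gives the β-keto ester under near-neutral conditions that spare the bromo lactone.

Step 8
Reactants: 11 methyl 4-(2-bromo-5-methyl-7-oxo-6-oxabicyclo[3.2.1]octan-1-yl)-3-oxobutanoate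
Product: 12 methyl 4-(2-bromo-5-methyl-7-oxo-6-oxabicyclo[3.2.1]octan-1-yl)-2-diazo-3-oxobutanoate (ring configuration as in 8)
Conditions: 4-acetamidobenzenesulfonyl azide, Et3N, MeCN, 0 °C → rt
Reagents that add atoms: 4-acetamidobenzenesulfonyl azide, CC(=O)Nc1ccc(cc1)S(=O)(=O)N=[N+]=[N-]
Why: Regitz diazo transfer to the only doubly activated methylene of the molecule.

Step 9
Reactants: 12 methyl 4-(2-bromo-5-methyl-7-oxo-6-oxabicyclo[3.2.1]octan-1-yl)-2-diazo-3-oxobutanoate
Product: 13 tricyclic bromo lactone β-keto ester (cyclopentanone fused across the bridgehead and the bridge carbon; new ring cis to the lactone ring; ester trans to the C–O bridgehead)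
Conditions: Rh2(OAc)4 (2 mol%), CH2Cl2, reflux, slow addition of 12
Reagents that add atoms: none
Why: Loss of N2 at the dirhodium centre gives an electrophilic carbenoid whose carbon inserts, through a three-centre transition state with retention, into a C–H bond of the bridging CH2 five atoms away; the closest known reaction type is the intramolecular 1,5 C–H insertion of α-diazo β-keto esters to 2-carbomethoxycyclopentanones, also used for trans-fused hydrindanones. The cyclopentanone is closed in the 1,5 mode by the new bond from the carbenoid carbon to the bridge carbon, the ring holding the bridgehead, its CH2, the ketone carbon and the two carbons just joined. Of the two bridge hydrogens only the one over the lactone bridge (equatorial on the six-membered chair) lets the new ring be cis-fused to the lactone ring and trans-fused to the carbocycle, the other demanding a trans-fused pair of five-membered rings, so the rigid bicycle fixes the new ring-fusion CH; the ester-bearing carbon is epimerisable, settles trans to the C–O bridgehead and is erased in step 10 anyway. Site selectivity is needed against the only other 1,5 hydrogen, the one geminal to bromine, which is inductively deactivated and sits on a crowded methine, and against capture by heteroatoms: alkyl bromides are tolerated by divalent rhodium carbenoids, and the ring ketone that would have formed a six-membered carbonyl ylide is no longer there. The lactone carbonyl can at most form a reversible ylide with no α-hydrogen to shift, and the carbenoid has no β-hydrogen for a 1,2-shift.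

Step 10
Reactants: 13 tricyclic bromo lactone β-keto ester
Product: 14 enol triflate of 13 (triflate on the former ketone carbon; alkene to the ester carbon)
Conditions: Tf2O, i-Pr2NEt, CH2Cl2, −78 °C
Reagents that add atoms: trifluoromethanesulfonic anhydride, O=S(=O)(OS(=O)(=O)C(F)(F)F)C(F)(F)F
Why: O-sulfonylation of the enolised β-keto ester (enol triflate formation), the only acidic carbonyl system present, which removes the stereocentre at the ester-bearing carbon on purpose.

Step 11
Reactants: 14 enol triflate
Product: 15 cyclopentene ester (conjugated methyl ester; alkene between the ester carbon and the former ketone carbon)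
Conditions: Pd(OAc)2 (5 mol%), PPh3 (10 mol%), HCO2H, n-Bu3N, DMF, 60 °C
Reagents that add atoms: none
Why: palladium-catalysed formate reduction of an enol triflate, in which zerovalent palladium inserts into the vinyl C–O bond, formate gives hydride with loss of CO2 and reductive elimination leaves the C–H bond, the unactivated secondary bromide being inert to this catalyst.

Step 12
Reactants: 15 cyclopentene ester
Product: 16 saturated ester with the ester cis to the C–O bridgehead (kinetic epimer)
Conditions: H2 (1 atm), 5% Rh/Al2O3, EtOAc, rt
Reagents that add atoms: none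
Why: heterogeneous hydrogenation of the conjugated alkene from the face opposite the cis-fused lactone ring, which delivers hydrogen to the convex face and leaves the ester on the concave one, rhodium on alumina being chosen because it spares C–Br bonds.

Step 13
Reactants: 16 saturated ester (kinetic epimer)
Product: 17 saturated ester with the ester trans to the C–O bridgehead
Conditions: NaOMe (0.3 equiv), MeOH, rt; AcOH
Reagents that add atoms: none
Why: base-mediated epimerisation of the ester α-carbon under thermodynamic control moves the ester to the convex face, trans to the C–O bridgehead as the target requires, while the equatorial bromide has no antiperiplanar hydrogen for elimination and the lactone carbonyl on its quaternary carbon is too hindered for methanolysis.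

Step 14
Reactants: 17 saturated ester
Product: 18 lactol alcohol (hydroxymethyl in place of the ester; lactol in place of the lactone)
Conditions: i-Bu2AlH (DIBAL-H, 4 equiv), CH2Cl2, −78 → −40 °C; Rochelle salt
Reagents that add atoms: none
Why: DIBAL-H reduction takes the methyl ester to the primary alcohol and stops at the lactol for the bridged lactone, whose tetrahedral aluminate cannot open within the rigid bicycle at low temperature.

Step 15
Reactants: 18 lactol alcohol
Product: 19 methyl acetal alcohol
Conditions: MeOH, PPTS (cat.), 4 Å sieves, rt
Reagents that add atoms: methanol, CO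
Why: acid-catalysed acetalisation of the lactol through the bridged oxocarbenium ion masks it for the organometallic steps, the primary alcohol on the opposite face of the cyclopentane being unable to reach the acetal carbon.

Step 16
Reactants: 19 methyl acetal alcohol
Product: 20 methyl acetal iodide
Conditions: PPh3, I2, imidazole, CH2Cl2, 0 °C → rt
Reagents that add atoms: iodine, II
Why: Appel-type iodination of the unhindered primary alcohol under imidazole buffering, which keeps the acetal intact.

Step 17
Reactants: 21 6-methylhept-5-en-2-one
Product: 22 methyl 7-methyl-3-oxooct-6-enoate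
Conditions: NaH, dimethyl carbonate, THF, reflux; 1 M HCl
Reagents that add atoms: dimethyl carbonate, COC(=O)OC
Why: Claisen-type C-acylation of the methyl ketone with dimethyl carbonate, which under equilibrating conditions ends on the methyl side as the stabilised β-keto ester enolate.

Step 18
Reactants: 22 methyl 7-methyl-3-oxooct-6-enoate
Product: 23 methyl 3-bromo-2,2-dimethyl-6-oxocyclohexane-1-carboxylate (racemic)
Conditions: Et2SBr·SbBrCl5, MeNO2, −25 °C
Reagents that add atoms: bromodiethylsulfonium bromopentachloroantimonate, CC[S+](Br)CC.Cl[Sb-](Cl)(Cl)(Cl)(Cl)Br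
Why: bromonium-initiated cation–olefin cyclisation terminated by the β-keto ester, in which the enol carbon attacks the tertiary end of the bromonium ion in a chair transition state and closes the six-membered ring with bromine next to the gem-dimethyl carbon, in racemic form.

Step 19
Reactants: 23 methyl 3-bromo-2,2-dimethyl-6-oxocyclohexane-1-carboxylate
Product: 24 rac-4-bromo-3,3-dimethylcyclohexan-1-one
Conditions: 48% aq. HBr, AcOH, 100 °C
Reagents that add atoms: none
Why: acid hydrolysis and decarboxylation of the β-keto ester, chosen over basic or halide-mediated dealkoxycarbonylation so that no enolate forms near the γ-bromide and no foreign halide can exchange with it.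

Step 20
Reactants: 24 rac-4-bromo-3,3-dimethylcyclohexan-1-one
Product: 25 (4S)-4-bromo-3,3-dimethylcyclohexan-1-one
Conditions: preparative supercritical-fluid chromatography on amylose tris(3,5-dimethylphenylcarbamate), CO2/MeOH
Reagents that add atoms: none
Why: resolution of a racemate by chromatography on a chiral stationary phase, a dependable way to one enantiomer of a bromide whose only stereocentre comes from a non-selective bromonium cyclisation, the absolute configuration to be confirmed by anomalous-dispersion X-ray analysis.

Step 21
Reactants: 20 methyl acetal iodide; 25 (4S)-4-bromo-3,3-dimethylcyclohexan-1-one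
Product: 28 tertiary alcohol (ring A joined; hydroxyl axial; cis to the ring-A bromine), via organolithium 26 (not isolated), via organocerium 27 (not isolated)
Conditions: t-BuLi (2.1 equiv), Et2O/pentane, −78 °C; CeCl3, THF, −78 °C; then 25 (1.5 equiv), −78 °C; NH4Cl
Reagents that add atoms: none
Why: iodine–lithium exchange (far faster for the primary iodide than any reaction of a secondary bromide at −78 °C), transmetallation to the weakly basic organocerium and 1,2-addition to the enolisable ketone, where attack anti to the axial 3-methyl group of the chair with bromine equatorial puts the new CH2 group equatorial and the hydroxyl axial and cis to bromine, the C-1 epimer from the bromine-axial chair being a separable ring-A diastereomer.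

Step 22
Reactants: 28 tertiary alcohol
Product: 29 tertiary acetate methyl acetal
Conditions: KN(SiMe3)2, THF, −78 °C; Ac2O, −78 → 0 °C
Reagents that add atoms: acetic anhydride, CC(=O)OC(C)=O
Why: O-acylation of the potassium alkoxide, used because the axial tertiary alcohol is too hindered for amine-catalysed acetylation, the alkoxide being unable to displace the ring bromide that lies cis to it.

Step 23
Reactants: 29 tertiary acetate methyl acetal
Product: 30 CNP0196016.1 (target)
Conditions: AcOH/THF/H2O (3:1:1), 45 °C
Reagents that add atoms: water, O
Why: mild acid hydrolysis of the methyl acetal through the oxocarbenium ion gives the lactol, which equilibrates to the anomer of the target, while the tertiary acetate and both secondary bromides are stable to dilute acetic acid.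

**Compound list**
1 | methyl 2-methoxy-5-methylbenzoate | COC(=O)c1cc(C)ccc1OC | starting material
2 | methyl 2-methoxy-5-methylcyclohexa-2,5-diene-1-carboxylate (racemic) | COC(=O)C1C=C(C)CC=C1OC | intermediate
3 | methyl 3-methyl-6-oxocyclohex-2-ene-1-carboxylate (racemic) | COC(=O)C1C=C(C)CCC1=O | intermediate
4 | allyl acetate | C=CCOC(C)=O | starting material
5 | methyl (1R)-3-methyl-6-oxo-1-(prop-2-en-1-yl)cyclohex-2-ene-1-carboxylate | C=CC[C@@]1(C(=O)OC)C=C(C)CCC1=O | intermediate
6 | (1R,5R)-5-methyl-1-(prop-2-en-1-yl)-6-oxabicyclo[3.2.1]octane-2,7-dione | C=CC[C@]12C(=O)O[C@](C)(CCC1=O)C2 | intermediate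
7 | (1R,2R,5R)-2-hydroxy-5-methyl-1-(prop-2-en-1-yl)-6-oxabicyclo[3.2.1]octan-7-one | C=CC[C@]12C(=O)O[C@](C)(CC[C@H]1O)C2 | intermediate
8 | (1S,2S,5R)-2-bromo-5-methyl-1-(prop-2-en-1-yl)-6-oxabicyclo[3.2.1]octan-7-one | C=CC[C@]12C(=O)O[C@](C)(CC[C@@H]1Br)C2 | intermediate
9 | 2-(2-bromo-5-methyl-7-oxo-6-oxabicyclo[3.2.1]octan-1-yl)acetic acid, ring configuration as in 8 | OC(=O)C[C@]12C(=O)O[C@](C)(CC[C@@H]1Br)C2 | intermediate
10 | acyl imidazole of acid 9 | O=C(C[C@]12C(=O)O[C@](C)(CC[C@@H]1Br)C2)n1ccnc1 | intermediate
11 | methyl 4-(2-bromo-5-methyl-7-oxo-6-oxabicyclo[3.2.1]octan-1-yl)-3-oxobutanoate, ring configuration as in 8 | COC(=O)CC(=O)C[C@]12C(=O)O[C@](C)(CC[C@@H]1Br)C2 | intermediate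
12 | methyl 4-(2-bromo-5-methyl-7-oxo-6-oxabicyclo[3.2.1]octan-1-yl)-2-diazo-3-oxobutanoate, ring configuration as in 8 | COC(=O)C(=[N+]=[N-])C(=O)C[C@]12C(=O)O[C@](C)(CC[C@@H]1Br)C2 | intermediate
13 | tricyclic bromo lactone β-keto ester (cyclopentanone cis-fused to the lactone ring; ester trans to the C–O bridgehead) | COC(=O)[C@@H]1C(=O)C[C@]23C(=O)O[C@](C)(CC[C@@H]2Br)[C@@H]13 | intermediate
14 | enol triflate of 13 | COC(=O)C1=C(OS(=O)(=O)C(F)(F)F)C[C@]23C(=O)O[C@](C)(CC[C@@H]2Br)[C@@H]13 | intermediate
15 | tricyclic cyclopentene ester | COC(=O)C1=CC[C@]23C(=O)O[C@](C)(CC[C@@H]2Br)[C@@H]13 | intermediate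
16 | saturated ester, ester cis to the C–O bridgehead | COC(=O)[C@H]1CC[C@]23C(=O)O[C@](C)(CC[C@@H]2Br)[C@@H]13 | intermediate
17 | saturated ester, ester trans to the C–O bridgehead | COC(=O)[C@@H]1CC[C@]23C(=O)O[C@](C)(CC[C@@H]2Br)[C@@H]13 | intermediate
18 | lactol alcohol | OC[C@@H]1CC[C@]23[C@H](O)O[C@](C)(CC[C@@H]2Br)[C@@H]13 | intermediate
19 | methyl acetal alcohol | OC[C@@H]1CC[C@]23[C@H](OC)O[C@](C)(CC[C@@H]2Br)[C@@H]13 | intermediate
20 | methyl acetal iodide | IC[C@@H]1CC[C@]23[C@H](OC)O[C@](C)(CC[C@@H]2Br)[C@@H]13 | intermediate
21 | 6-methylhept-5-en-2-one | CC(=O)CCC=C(C)C | starting material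
22 | methyl 7-methyl-3-oxooct-6-enoate | COC(=O)CC(=O)CCC=C(C)C | intermediate
23 | methyl 3-bromo-2,2-dimethyl-6-oxocyclohexane-1-carboxylate (racemic) | COC(=O)C1C(=O)CCC(Br)C1(C)C | intermediate
24 | rac-4-bromo-3,3-dimethylcyclohexan-1-one | O=C1CCC(Br)C(C)(C)C1 | intermediate
25 | (4S)-4-bromo-3,3-dimethylcyclohexan-1-one | O=C1CC[C@H](Br)C(C)(C)C1 | intermediate
26 | primary organolithium from iodide 20 | [Li]C[C@@H]1CC[C@]23[C@H](OC)O[C@](C)(CC[C@@H]2Br)[C@@H]13 | intermediate
27 | dichlorocerium reagent from 26 | Cl[Ce](Cl)C[C@@H]1CC[C@]23[C@H](OC)O[C@](C)(CC[C@@H]2Br)[C@@H]13 | intermediate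
28 | tertiary alcohol with ring A attached (hydroxyl axial, cis to the ring-A bromine) | O[C@]1(C[C@@H]2CC[C@]34[C@H](OC)O[C@](C)(CC[C@@H]3Br)[C@@H]24)CC[C@H](Br)C(C)(C)C1 | intermediate
29 | tertiary acetate methyl acetal | CC(=O)O[C@]1(C[C@@H]2CC[C@]34[C@H](OC)O[C@](C)(CC[C@@H]3Br)[C@@H]24)CC[C@H](Br)C(C)(C)C1 | intermediate
30 | CNP0196016.1 | CC(=O)O[C@]1(C[C@@H]2CC[C@]34[C@H](O)O[C@](C)(CC[C@@H]3Br)[C@@H]24)CC[C@H](Br)C(C)(C)C1 | target

**Step count**
Total: 23 steps. Longest linear sequence: 19 steps (steps 1–16 and 21–23); ring A takes 4 steps (17–20).

**Steps most likely to fail**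

Step 9 (key step). The carbenoid may be diverted before it reaches the electron-poor bridge C–H: insertion at the C–H geminal to bromine, capture by bromine or lactone lone pairs, or dimerisation. The fallback sets out from 5 and comes back at 13; it brings the missing carbon to the bridge by a radical allylation and closes the cyclopentanone by a Dieckmann condensation. Iodolactonisation of 5 (I2, MeCN) gives the iodo keto lactone F1, with iodine on the bridge carbon anti to the lactone. Keck allylation (allylSnBu3, AIBN, benzene, 80 °C) should deliver the allyl group to the bridge radical from the side of the small lactone bridge and give the diallyl keto lactone F2. Reduction with LiBH(s-Bu)3 gives the axial alcohol F3, and Appel bromination gives the bromide F4. Cleavage of both alkenes (RuCl3, NaIO4) gives the diacid F5, which Me3SiCHN2 in MeOH converts into the dimethyl ester F6. Dieckmann condensation (t-BuOK, THF) is expected to close through the less hindered methylene of the bridge arm onto the ester of the bridgehead arm and return 13; the regioisomeric keto ester, if formed, is removed.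

Step 5. The axial alkoxyphosphonium group may be lost by elimination toward the ring CH2 instead of being displaced at the neopentylic carbon, or step 4 may deliver the equatorial alcohol, which would invert to the axial bromide. The fallback sets out from 6 and comes back at 8; it uses the other alcohol epimer and a substitution with retention. NaBH4 (MeOH/CH2Cl2, −40 °C) attacks axially and gives the equatorial alcohol F7. Quinoline-8-sulfonyl chloride (pyridine, DMAP) gives the chelating quinoline-8-sulfonate F8. TiBr4 (CH2Cl2, −78 → 0 °C) binds the sulfonate and the ring nitrogen and delivers bromide from the front side, giving 8 with retention.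

Step 21. Selectivity between the two ring-A chairs in the ketone addition may be low, since attack on the bromine-axial chair gives the C-1 epimer; enolisation of the ketone or metalation at a C–Br bond may add to the loss. The fallback sets out from 25 and 20 and comes back at 29; it reverses the polarity and brings in the oxygen by oxidation, so that the stereo-determining step no longer involves a ring carbonyl whose dipole favours the bromine-axial chair. Van Leusen reductive cyanation of 25 (TosMIC, t-BuOK, DME/EtOH) gives the ring-A nitrile F9. Its lithium anion (LiN(i-Pr)2, THF, −78 °C) is alkylated by iodide 20 along the equatorial direction, anti to the axial methyl group, and gives the quaternary nitrile F10 with the cyano group axial. MeLi (Et2O, 0 °C) followed by hydrolysis of the imine on wet silica gives the methyl ketone F11. Baeyer–Villiger oxidation (mCPBA, NaHCO3, CH2Cl2), in which the tertiary carbon migrates with retention, gives the acetate 29.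

**Further compounds**
F1 | step 9 | 8-iodo-5-methyl-1-(prop-2-en-1-yl)-6-oxabicyclo[3.2.1]octane-2,7-dione (iodine anti to the lactone bridge) | C=CC[C@]12C(=O)O[C@](C)(CCC1=O)[C@@H]2I
F2 | step 9 | 5-methyl-1,8-di(prop-2-en-1-yl)-6-oxabicyclo[3.2.1]octane-2,7-dione (8-allyl syn to the lactone bridge) | C=CC[C@]12C(=O)O[C@](C)(CCC1=O)[C@H]2CC=C
F3 | step 9 | axial alcohol of F2 | C=CC[C@]12C(=O)O[C@](C)(CC[C@H]1O)[C@H]2CC=C
F4 | step 9 | equatorial bromide from F3 | C=CC[C@]12C(=O)O[C@](C)(CC[C@@H]1Br)[C@H]2CC=C
F5 | step 9 | bromo lactone diacid | OC(=O)C[C@]12C(=O)O[C@](C)(CC[C@@H]1Br)[C@H]2CC(=O)O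
F6 | step 9 | bromo lactone dimethyl ester | COC(=O)C[C@]12C(=O)O[C@](C)(CC[C@@H]1Br)[C@H]2CC(=O)OC
F7 | step 5 | equatorial alcohol (hydroxyl cis to the lactone bridge) | C=CC[C@]12C(=O)O[C@](C)(CC[C@@H]1O)C2
F8 | step 5 | quinoline-8-sulfonate of F7 | C=CC[C@]12C(=O)O[C@](C)(CC[C@@H]1OS(=O)(=O)c1cccc3cccnc13)C2
F9 | step 21 | (4S)-4-bromo-3,3-dimethylcyclohexane-1-carbonitrile (C-1 epimers) | N#CC1CC[C@H](Br)C(C)(C)C1
F10 | step 21 | quaternary ring-A nitrile (cyano axial) | N#C[C@]1(C[C@@H]2CC[C@]34[C@H](OC)O[C@](C)(CC[C@@H]3Br)[C@@H]24)CC[C@H](Br)C(C)(C)C1
F11 | step 21 | ring-A methyl ketone (acetyl axial) | CC(=O)[C@]1(C[C@@H]2CC[C@]34[C@H](OC)O[C@](C)(CC[C@@H]3Br)[C@@H]24)CC[C@H](Br)C(C)(C)C1
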